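**Retrosynthetic overview**
- C10–OH comes from a C10–B(pin) bond (oxidation with retention). The C15 acetate is put on while C10 is still carbon–boron, so the two secondary oxygens never have to be told apart.
- Key disconnection C10–C11: chiral-palladium Suzuki coupling of a geminal bis(boronate) with an east (E)-vinyl bromide. C10 acts as a masked α-hydroxy carbanion, so two normally electrophilic carbons are joined and the catalyst sets C10. The same carbon was joined to C9 earlier by alkylating lithiated CH2(Bpin)2 with the west allylic bromide.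
- East vinyl bromide epoxy ester: Shi epoxidation ⇐ Johnson–Claisen rearrangement (E-olefin) ⇐ isopropenyl Grignard addition ⇐ carboalumination/bromination of 4-pentyn-1-ol.
- West allylic bromide: copper-catalysed SN2' opening of isoprene monoxide by furan-3-ylmethylmagnesium chloride, then Appel bromination.
- Rings: the furan is bought intact; the C15–C16 oxirane is formed first and is then turned into the γ-lactone by acid-triggered 5-exo opening (inversion at C16) in the work-up of the key coupling.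

Assumption: 3-(chloromethyl)furan is taken as a catalogue compound, and the sense of induction of the ligand in step 9 is not assigned in advance.

**Step 1**
Reactants: 1 3-(chloromethyl)furan; 2 2-ethenyl-2-methyloxirane (isoprene monoxide)
Product: 4 (2E)-5-(furan-3-yl)-2-methylpent-2-en-1-ol, via furan-3-ylmethylmagnesium chloride 3 (not isolated)
Conditions: Mg, THF, 0 °C to rt; CuBr·SMe2 (10 mol %), −30 °C; then 2, −30 to 0 °C
Reagents that add atoms: none
Why: Copper-catalysed SN2' (anti) opening of the vinyl epoxide by the Grignard reagent forms the C–C bond at the vinyl terminus and gives the E-trisubstituted allylic alcohol (E:Z about 9:1, Z isomer removed by chromatography); no stereocentre is formed.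

**Step 2**
Reactants: 4 (2E)-5-(furan-3-yl)-2-methylpent-2-en-1-ol
Product: 5 3-[(3E)-5-bromo-4-methylpent-3-en-1-yl]furan
Conditions: CBr4, PPh3, CH2Cl2, 0 °C
Reagents that add atoms: tetrabromomethane BrC(Br)(Br)Br
Why: Appel bromination of the primary allylic alcohol is neutral, so the acid-sensitive furan survives and the olefin keeps its position and E geometry.

**Step 3**
Reactants: 5 3-[(3E)-5-bromo-4-methylpent-3-en-1-yl]furan; 6 bis(4,4,5,5-tetramethyl-1,3,2-dioxaborolan-2-yl)methane
Product: 8 2,2'-[(3E)-6-(furan-3-yl)-3-methylhex-3-ene-1,1-diyl]bis(4,4,5,5-tetramethyl-1,3,2-dioxaborolane), via lithiated bis(pinacolboryl)methane 7 (not isolated)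
Conditions: LiTMP (from n-BuLi and 2,2,6,6-tetramethylpiperidine), THF, 0 °C; then 5, 0 °C to rt
Reagents that add atoms: none
Why: SN2 alkylation of the boron-stabilised carbanion (a masked hydroxymethyl dianion, i.e. a reversed-polarity C10 synthon) with the primary allylic bromide joins C9 to C10; the two boryl groups remain enantiotopic, so no stereocentre exists yet.

**Step 4**
Reactants: 9 pent-4-yn-1-ol
Product: 11 (4E)-5-bromo-4-methylpent-4-en-1-ol, via alkenylalane 10 (not isolated)
Conditions: AlMe3 (3 equiv), Cp2ZrCl2 (25 mol %), CH2Cl2, 0 °C to rt; then NBS, THF, −30 to 0 °C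
Reagents that add atoms: trimethylaluminium C[Al](C)C; N-bromosuccinimide O=C1CCC(=O)N1Br
Why: Negishi zirconium-catalysed carboalumination adds methyl and aluminium syn across the terminal alkyne with aluminium at the terminus, and bromodealumination with retention gives the E-vinyl bromide.

**Step 5**
Reactants: 11 (4E)-5-bromo-4-methylpent-4-en-1-ol
Product: 12 (4E)-5-bromo-4-methylpent-4-enal
Conditions: TEMPO (10 mol %), PhI(OAc)2, CH2Cl2, rt
Reagents that add atoms: none
Why: Oxoammonium (TEMPO) oxidation stops cleanly at the aldehyde and leaves the vinyl bromide untouched.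

**Step 6**
Reactants: 12 (4E)-5-bromo-4-methylpent-4-enal; 13 prop-1-en-2-ylmagnesium bromide
Product: 14 (6E)-7-bromo-2,6-dimethylhepta-1,6-dien-3-ol (racemic)
Conditions: THF, −78 to 0 °C
Reagents that add atoms: none
Why: Grignard 1,2-addition to the aldehyde; the new carbinol centre is left racemic because it is erased in step 7.

**Step 7**
Reactants: 14 (6E)-7-bromo-2,6-dimethylhepta-1,6-dien-3-ol; 15 1,1,1-triethoxyethane (triethyl orthoacetate)
Product: 18 ethyl (4E,8E)-9-bromo-4,8-dimethylnona-4,8-dienoate, via mixed orthoester 16 (not isolated), via ketene acetal 17 (not isolated)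
Conditions: EtCO2H (10 mol %), neat 15, 140 °C, EtOH distilled off
Reagents that add atoms: none
Why: Johnson–Claisen rearrangement through a chair transition state with the chain equatorial gives the E-trisubstituted C15=C16 olefin (above 95:5) and the two-carbon ester extension.

**Step 8**
Reactants: 18 ethyl (4E,8E)-9-bromo-4,8-dimethylnona-4,8-dienoate
Product: 19 ethyl 3-[(2R,3R)-3-[(3E)-4-bromo-3-methylbut-3-en-1-yl]-2-methyloxiran-2-yl]propanoate
Conditions: D-fructose-derived Shi ketone (30 mol %), Oxone (2KHSO5·KHSO4·K2SO4), K2CO3, n-Bu4NHSO4, MeCN/CH2(OMe)2/aq buffer pH 10.5, 0 °C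
Reagents that add atoms: potassium peroxymonosulfate [K+].[O-]S(=O)(=O)OO
Why: Shi asymmetric epoxidation (chiral dioxirane, spiro transition state) attacks only the electron-rich trisubstituted olefin, the bromoalkene being deactivated, and sets C15 and C16 as (R,R) in about 90–95 % ee.

**Step 9**
Reactants: 8 2,2'-[(3E)-6-(furan-3-yl)-3-methylhex-3-ene-1,1-diyl]bis(4,4,5,5-tetramethyl-1,3,2-dioxaborolane); 19 ethyl 3-[(2R,3R)-3-[(3E)-4-bromo-3-methylbut-3-en-1-yl]-2-methyloxiran-2-yl]propanoate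
Product: 22 (5S)-5-[(1R,4E,6S,8E)-11-(furan-3-yl)-1-hydroxy-4,8-dimethyl-6-(4,4,5,5-tetramethyl-1,3,2-dioxaborolan-2-yl)undeca-4,8-dien-1-yl]-5-methyloxolan-2-one, via potassium epoxy carboxylate 20 (not isolated), via epoxy acid 21 (not isolated)
Conditions: Pd(OAc)2 (5 mol %), TADDOL-derived dimethylphosphoramidite (10 mol %, enantiomer chosen to give (S)-C10), KOH (8 M aq), 1,4-dioxane, rt; then aq KHSO4 to pH 3, CSA (5 mol %), CH2Cl2, rt
Reagents that add atoms: potassium hydroxide [K+].[OH-]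
Why: Enantiotopic-group-selective Suzuki–Miyaura coupling of the geminal bis(boronate), in which hydroxide-activated stereoinvertive transmetalation of one boryl group to the chiral vinylpalladium complex sets C10 as S under catalyst control with the E-olefin retained, the diboryl carbon acting as an α-hydroxy carbanion equivalent toward the electrophilic vinyl bromide carbon; the KOH also saponifies the ester, and acidification triggers 5-exo opening of the epoxide by the carboxyl group with inversion at C16, giving the (16S) lactone beside the untouched (15R) carbinol.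

**Step 10**
Reactants: 22 (5S)-5-[(1R,4E,6S,8E)-11-(furan-3-yl)-1-hydroxy-4,8-dimethyl-6-(4,4,5,5-tetramethyl-1,3,2-dioxaborolan-2-yl)undeca-4,8-dien-1-yl]-5-methyloxolan-2-one
Product: 23 (1R,4E,6S,8E)-11-(furan-3-yl)-4,8-dimethyl-1-[(2S)-2-methyl-5-oxooxolan-2-yl]-6-(4,4,5,5-tetramethyl-1,3,2-dioxaborolan-2-yl)undeca-4,8-dien-1-yl acetate
Conditions: Ac2O, DMAP (20 mol %), pyridine, CH2Cl2, rt
Reagents that add atoms: acetic anhydride CC(=O)OC(C)=O
Why: DMAP-catalysed acylation of the only free hydroxyl group (C15); C10 is still masked as a C–B bond, so no differentiation is needed and no stereocentre is touched.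

**Step 11**
Reactants: 23 (1R,4E,6S,8E)-11-(furan-3-yl)-4,8-dimethyl-1-[(2S)-2-methyl-5-oxooxolan-2-yl]-6-(4,4,5,5-tetramethyl-1,3,2-dioxaborolan-2-yl)undeca-4,8-dien-1-yl acetate
Product: 25 15-acetylirciformonin B [(1R,4E,6S,8E)-11-(furan-3-yl)-6-hydroxy-4,8-dimethyl-1-[(2S)-2-methyl-5-oxooxolan-2-yl]undeca-4,8-dien-1-yl acetate], via borate ester 24 (not isolated)
Conditions: NaBO3·4H2O, THF/H2O (1:1), rt
Reagents that add atoms: sodium perborate [Na+].[O-]OB=O
Why: Perborate oxidation of the allylic C–B bond (1,2-migration from boron to oxygen) proceeds with retention at C10 and without allylic transposition, and the mild medium spares the hindered acetate and the lactone.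

**Compound list**
1 | 3-(chloromethyl)furan | ClCc1ccoc1 | starting material
2 | 2-ethenyl-2-methyloxirane (isoprene monoxide, racemic) | CC1(C=C)CO1 | starting material
3 | furan-3-ylmethylmagnesium chloride | Cl[Mg]Cc1ccoc1 | intermediate
4 | (2E)-5-(furan-3-yl)-2-methylpent-2-en-1-ol | OC/C(C)=C/CCc1ccoc1 | intermediate
5 | 3-[(3E)-5-bromo-4-methylpent-3-en-1-yl]furan | BrC/C(C)=C/CCc1ccoc1 | intermediate
6 | bis(4,4,5,5-tetramethyl-1,3,2-dioxaborolan-2-yl)methane | C(B1OC(C)(C)C(C)(C)O1)B1OC(C)(C)C(C)(C)O1 | starting material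
7 | [bis(4,4,5,5-tetramethyl-1,3,2-dioxaborolan-2-yl)methyl]lithium | [Li]C(B1OC(C)(C)C(C)(C)O1)B1OC(C)(C)C(C)(C)O1 | intermediate
8 | 2,2'-[(3E)-6-(furan-3-yl)-3-methylhex-3-ene-1,1-diyl]bis(4,4,5,5-tetramethyl-1,3,2-dioxaborolane) | C(C/C(C)=C/CCc1ccoc1)(B1OC(C)(C)C(C)(C)O1)B1OC(C)(C)C(C)(C)O1 | intermediate
9 | pent-4-yn-1-ol | C#CCCCO | starting material
10 | dimethyl[(1E)-5-[(dimethylalumanyl)oxy]-2-methylpent-1-en-1-yl]alumane | C[Al](C)/C=C(C)/CCCO[Al](C)C | intermediate
11 | (4E)-5-bromo-4-methylpent-4-en-1-ol | Br/C=C(C)/CCCO | intermediate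
12 | (4E)-5-bromo-4-methylpent-4-enal | Br/C=C(C)/CCC=O | intermediate
13 | prop-1-en-2-ylmagnesium bromide (isopropenylmagnesium bromide) | CC(=C)[Mg]Br | starting material
14 | (6E)-7-bromo-2,6-dimethylhepta-1,6-dien-3-ol (racemic) | Br/C=C(C)/CCC(O)C(C)=C | intermediate
15 | 1,1,1-triethoxyethane (triethyl orthoacetate) | CCOC(C)(OCC)OCC | starting material
16 | (6E)-7-bromo-3-(1,1-diethoxyethoxy)-2,6-dimethylhepta-1,6-diene | Br/C=C(C)/CCC(OC(C)(OCC)OCC)C(C)=C | intermediate
17 | (6E)-7-bromo-3-[(1-ethoxyethenyl)oxy]-2,6-dimethylhepta-1,6-diene | Br/C=C(C)/CCC(OC(=C)OCC)C(C)=C | intermediate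
18 | ethyl (4E,8E)-9-bromo-4,8-dimethylnona-4,8-dienoate | Br/C=C(C)/CC/C=C(C)/CCC(=O)OCC | intermediate
19 | ethyl 3-[(2R,3R)-3-[(3E)-4-bromo-3-methylbut-3-en-1-yl]-2-methyloxiran-2-yl]propanoate | Br/C=C(C)/CC[C@H]1O[C@]1(C)CCC(=O)OCC | intermediate
20 | potassium 3-[(2R,3R)-3-[(3E,5S,7E)-10-(furan-3-yl)-3,7-dimethyl-5-(4,4,5,5-tetramethyl-1,3,2-dioxaborolan-2-yl)deca-3,7-dien-1-yl]-2-methyloxiran-2-yl]propanoate | c1occc1CC/C=C(C)/C[C@H](B1OC(C)(C)C(C)(C)O1)/C=C(C)/CC[C@H]1O[C@]1(C)CCC(=O)[O-].[K+] | intermediate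
21 | 3-[(2R,3R)-3-[(3E,5S,7E)-10-(furan-3-yl)-3,7-dimethyl-5-(4,4,5,5-tetramethyl-1,3,2-dioxaborolan-2-yl)deca-3,7-dien-1-yl]-2-methyloxiran-2-yl]propanoic acid | c1occc1CC/C=C(C)/C[C@H](B1OC(C)(C)C(C)(C)O1)/C=C(C)/CC[C@H]1O[C@]1(C)CCC(=O)O | intermediate
22 | (5S)-5-[(1R,4E,6S,8E)-11-(furan-3-yl)-1-hydroxy-4,8-dimethyl-6-(4,4,5,5-tetramethyl-1,3,2-dioxaborolan-2-yl)undeca-4,8-dien-1-yl]-5-methyloxolan-2-one | O[C@H](CC/C(C)=C/[C@@H](B1OC(C)(C)C(C)(C)O1)C/C(C)=C/CCc1ccoc1)[C@]1(C)CCC(=O)O1 | intermediate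
23 | (1R,4E,6S,8E)-11-(furan-3-yl)-4,8-dimethyl-1-[(2S)-2-methyl-5-oxooxolan-2-yl]-6-(4,4,5,5-tetramethyl-1,3,2-dioxaborolan-2-yl)undeca-4,8-dien-1-yl acetate | CC(=O)O[C@H](CC/C(C)=C/[C@@H](B1OC(C)(C)C(C)(C)O1)C/C(C)=C/CCc1ccoc1)[C@]1(C)CCC(=O)O1 | intermediate
24 | (1R,4E,6S,8E)-11-(furan-3-yl)-4,8-dimethyl-1-[(2S)-2-methyl-5-oxooxolan-2-yl]-6-[(4,4,5,5-tetramethyl-1,3,2-dioxaborolan-2-yl)oxy]undeca-4,8-dien-1-yl acetate | CC(=O)O[C@H](CC/C(C)=C/[C@@H](OB1OC(C)(C)C(C)(C)O1)C/C(C)=C/CCc1ccoc1)[C@]1(C)CCC(=O)O1 | intermediate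
25 | 15-acetylirciformonin B, (1R,4E,6S,8E)-11-(furan-3-yl)-6-hydroxy-4,8-dimethyl-1-[(2S)-2-methyl-5-oxooxolan-2-yl]undeca-4,8-dien-1-yl acetate | CC(=O)O[C@H](CC/C(C)=C/[C@@H](O)C/C(C)=C/CCc1ccoc1)[C@]1(C)CCC(=O)O1 | target

**Step count and risk**
Total: 11 steps. Longest linear sequence: 8 steps (4, 5, 6, 7, 8, 9, 10, 11); the west branch is 3 steps (1, 2, 3).

Stereochemical bookkeeping:
- C15 (R): set in step 8 and never touched again.
- C16 (S): set as R in step 8 and inverted in step 9.
- C10 (S): set in step 9 and carried with retention through step 11.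
- The minor C10 epimer (expected 5–10 %) and the minor enantiomeric series from step 8 are diastereomers of 22 and 25 and are removed by chromatography.

Most likely to fail:

1. **Step 9.** The enantioselectivity may be lower with a β,β-disubstituted vinyl bromide. The epoxide and carboxylate must survive 8 M KOH, and the allyl boronate must survive the acid-triggered lactonisation. The fallback sets out from 8 and 19 and returns at 25, giving up catalyst control at C10. The two are coupled with achiral Pd[P(t-Bu)3]2 and aqueous KOH, oxidised in the same flask with NaBO3·4H2O and acidified to give the C10-epimeric diol lactone F1. MnO2 in CH2Cl2 oxidises only the allylic C10 hydroxyl to the hydroxy enone F2. Ac2O/pyridine at 0 °C acetylates C15 to give the acetoxy enone F3. Reduction with (R)-2-methyl-CBS-oxazaborolidine and catecholborane in toluene at −78 °C, the alkenyl group acting as the large substituent, then sets (S)-C10 and gives 25.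

2. **Step 1.** The Grignard reagent can attack the epoxide directly (SN2) or react through furan C2, and the E:Z ratio may be poor. The fallback sets out from 1 and returns at 4. Grignard reagent 3 is coupled with 1-chloro-3-methylbut-2-ene under Li2CuCl4 catalysis in THF at 0 °C to give perillene, 3-(4-methylpent-3-en-1-yl)furan F4. Its E-methyl group is then hydroxylated with SeO2 (catalytic) and t-BuOOH in CH2Cl2, followed by NaBH4 to return any enal, giving 4 with the E geometry fixed by the ene/[2,3] mechanism.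

3. **Step 11.** The acetate may be partly cleaved or the lactone opened under perborate, or the allyl boronate may be lost on the way through step 10. The fallback sets out from 22 and returns at 25. Compound 22 is oxidised first with NaBO3·4H2O to the 15-deacetyl diol F5. The less hindered allylic C10 hydroxyl is silylated selectively (TESCl, imidazole, CH2Cl2, −40 °C) to give the triethylsilyl ether F6. The hindered C15 hydroxyl is acetylated (Ac2O, DMAP, pyridine) to give the silyl ether acetate F7, and HF·pyridine in THF at 0 °C removes the silyl group to give 25.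

**Further compounds**
F1 | step 9 | (5S)-5-[(1R,4E,8E)-11-(furan-3-yl)-1,6-dihydroxy-4,8-dimethylundeca-4,8-dien-1-yl]-5-methyloxolan-2-one (both C6 epimers) | O[C@H](CC/C(C)=C/C(O)C/C(C)=C/CCc1ccoc1)[C@]1(C)CCC(=O)O1
F2 | step 9 | (5S)-5-[(1R,4E,8E)-11-(furan-3-yl)-1-hydroxy-4,8-dimethyl-6-oxoundeca-4,8-dien-1-yl]-5-methyloxolan-2-one | O[C@H](CC/C(C)=C/C(=O)C/C(C)=C/CCc1ccoc1)[C@]1(C)CCC(=O)O1
F3 | step 9 | (1R,4E,8E)-11-(furan-3-yl)-4,8-dimethyl-1-[(2S)-2-methyl-5-oxooxolan-2-yl]-6-oxoundeca-4,8-dien-1-yl acetate | CC(=O)O[C@H](CC/C(C)=C/C(=O)C/C(C)=C/CCc1ccoc1)[C@]1(C)CCC(=O)O1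
F4 | step 1 | 3-(4-methylpent-3-en-1-yl)furan (perillene) | CC(C)=CCCc1ccoc1
F5 | step 11 | (5S)-5-[(1R,4E,6S,8E)-11-(furan-3-yl)-1,6-dihydroxy-4,8-dimethylundeca-4,8-dien-1-yl]-5-methyloxolan-2-one | O[C@H](CC/C(C)=C/[C@@H](O)C/C(C)=C/CCc1ccoc1)[C@]1(C)CCC(=O)O1
F6 | step 11 | (5S)-5-[(1R,4E,6S,8E)-11-(furan-3-yl)-1-hydroxy-4,8-dimethyl-6-[(triethylsilyl)oxy]undeca-4,8-dien-1-yl]-5-methyloxolan-2-one | O[C@H](CC/C(C)=C/[C@@H](O[Si](CC)(CC)CC)C/C(C)=C/CCc1ccoc1)[C@]1(C)CCC(=O)O1
F7 | step 11 | (1R,4E,6S,8E)-11-(furan-3-yl)-4,8-dimethyl-1-[(2S)-2-methyl-5-oxooxolan-2-yl]-6-[(triethylsilyl)oxy]undeca-4,8-dien-1-yl acetate | CC(=O)O[C@H](CC/C(C)=C/[C@@H](O[Si](CC)(CC)CC)C/C(C)=C/CCc1ccoc1)[C@]1(C)CCC(=O)O1
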